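The readings are simulated for substances that don't exist, noise included.

The ratio of right-handed substrate charged to right-handed substrate found tells how far a racemate has moved from its symmetric start, where right-handed substrate stands at 50.0% of the substrate charged. The natural logarithm of that ratio is here called the depth, d.

common to all: free catalyst 0.05 mol%; racemization catalyst 4.8 mol%
- ash: left-handed substrate 0.15 M; right-handed substrate 0.15 M; reagent 4 equiv; run made earlier
- flask: left-handed substrate 0.10 M; right-handed substrate 0.10 M; reagent 4.00 equiv; time 20 h

- ash (time / min: left-handed product / %, right-handed substrate / %): 30.0: 49.4, 36.0; 60.0: 52.0, 36.3; 90.0: 54.9, 36.7; 120: 54.0, 34.8

(readings scatter by 0.5 percentage points)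

- free catalyst is single-handed; left-handed substrate and right-handed substrate are mirror images of each other, charged as a racemate, each of them at the stated concentration
- the reaction counts as stopped when no species that holds the left-handed substrate and right-handed substrate together changes by six tenths of a point or more over the second half of the time
- no earlier run changes the charge of racemization catalyst; that part of a forecast is a guess
- no earlier run changes the charge of free catalyst; that part of a forecast is a guess

- at 20 h, what has stopped the reaction, if anything has (all of the left-handed substrate has reacted / the reagent has run out first / no working catalyst is left / it is still moving / forward and back rates have come level)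
- left-handed product at 20 h, in percent of the left-handed substrate and right-handed substrate together charged
- right-handed substrate at 20 h, in percent of the left-handed substrate and right-handed substrate together charged

In the ash run, right-handed substrate reads between 34.8% and 36.7% from 30.0 min on, with a mean of 36.0%, so the depth read there is 0.330.

For the asked flask, the upper bound is 50.0%, no loss at all. The lower bound is the ash mean, 36.0%, on the assumption that dilution does not deepen the loss. The bracket can be tightened, since the flask has 0.667 of the ash concentrations at the same equivalents and loadings. This is a reckoning of its own, not the forecast's. If d follows reagent concentration, right-handed substrate ends at 40.1%; if d follows free catalyst concentration as well, it ends at 43.2%.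

The forecast gives "no working catalyst is left", with 47% of left-handed product (36% to 57%) and 39% of right-handed substrate (35% to 43%). Its ground is: “If catalyst lifetime stays the same, conversion before death falls”. Its central value for right-handed substrate lies below the bracket, though its range overlaps the bracket.

At 20 h the flask holds 45.5% of left-handed product and 41.4% of right-handed substrate, the latter inside the bracket. The outcome is "the reagent has run out first": reagent stands at 0% of its charge.

    racemization catalyst → spent catalyst (k = 0.966 min⁻¹)
    reagent + free catalyst + left-handed substrate → free catalyst + left-handed product (k = 7670 M⁻² min⁻¹)
    left-handed substrate + racemization catalyst ⇌ right-handed substrate + racemization catalyst, rate k3*[racemization catalyst]*[left-handed substrate] forward; the back reaction follows from the equilibrium constant (k = 409 M⁻¹ min⁻¹)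
    2 reagent → homo dimer (k = 0.310 M⁻¹ min⁻¹)
    reagent + free catalyst + right-handed substrate → free catalyst + right-handed product (k = 357 M⁻² min⁻¹)

The flask's depth is 0.189. A neighbouring flask charged with 1.00 equiv of reagent has 0.167 of the ash reagent concentration. The same reckoning therefore brackets its right-handed substrate between 47.3% and 48.2%. That neighbouring flask holds 46.8% of right-handed substrate at 20.0 h.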